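**Retrosynthetic overview**
1. The last bond made is the C2–O bond of the ketone. It comes from a regioselective Wacker-type oxidation (oxygen from water, O2 as terminal oxidant) of the C1=C2 double bond of 5-(henicos-1-enyl)resorcinol, with oxygen going to the homobenzylic carbon.
2. The alkene comes from a Wittig olefination of unprotected 3,5-dihydroxybenzaldehyde with the C20 ylide, which is made in the same flask from 1-bromoicosane and PPh3.
3. No ring is formed. The resorcinol ring is bought intact, and there are no protecting groups and no stereocentres.

Assumption: the target SMILES holds no stereocentre and no configured double bond, so the compound is achiral and there is no enantiomer to select. The chain is read as 20 carbons from CH3 up to and including C=O, plus the benzylic CH2 (a henicosan-2-one chain).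

**Step 1**
Reactants: 1 1-bromoicosane; 2 triphenylphosphine; 3 3,5-dihydroxybenzaldehyde
Product: 6 5-(henicos-1-en-1-yl)benzene-1,3-diol (Z/E mixture), via icosyltriphenylphosphonium bromide 4 (not isolated), via icosylidenetriphenylphosphorane 5 (not isolated)
Conditions: 1 (1.25 equiv), 2 (1.30 equiv), neat, 130 °C, 16 h, Ar; then THF, KOtBu (3.3 equiv), 0 °C, 30 min; then 3 (1.0 equiv) in THF, 0 °C to rt, 12 h; 1 M HCl work-up, SiO2
Reagents that add atoms: none
Why: SN2 quaternisation of PPh3 by the primary bromide, deprotonation to the non-stabilised ylide and Wittig olefination follow one another in one flask; two further equivalents of KOtBu hold the phenols as phenoxides, which sit meta to the formyl group and so do not deactivate it by conjugation; the slight excess of PPh3 leaves no bromide 1 to O-alkylate the phenoxides; no stereocentre is formed, and the Z/E ratio (Z major) does not matter because both isomers give 8.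

**Step 2**
Reactants: 6 5-(henicos-1-en-1-yl)benzene-1,3-diol (Z/E mixture)
Product: 8 1-(3,5-dihydroxyphenyl)henicosan-2-one (target CNP0332609.0), via enol 7 (not isolated)
Conditions: [Pd(MeCN)4](BF4)2 (5 mol %), 4,5-diazafluoren-9-one (6 mol %), O2 (1 atm), DMA/H2O 9:1, 50 °C, 24 h
Reagents that add atoms: water, O
Why: Proposed new method: a copper-, chloride- and quinone-free aerobic Wacker–Tsuji-type oxidation tuned to oxygenate the homobenzylic carbon of a long-chain β-alkylstyrene that carries free phenols. The cationic hydroxo complex formed from [Pd(MeCN)4](BF4)2, the diazafluorenone ligand and water binds C1=C2 and inserts it syn into the Pd–OH bond, so palladium ends at C1, where the coordination site freed by the insertion is filled by η3-benzyl binding, and oxygen ends at C2. The two meta OH groups (σm > 0) give no support to the rival attack of water at C1. With palladium at C1 the only β-hydrogen is the carbinol H at C2, so β-hydride elimination can give only enol 7, which tautomerises to 8 (C27H46O2 + O = C27H46O3). Zerovalent palladium is returned to divalent palladium directly by O2, as in ligand-supported aerobic palladium oxidations. Conjugation holds the alkene against chain walking, the meta OH groups cannot cyclise onto it, the absence of acetate disfavours allylic C–H cleavage, and no one-electron oxidant (copper salt, quinone, metal-oxo species) is present to attack the resorcinol. The closest known reaction types are the Wacker–Tsuji oxidation of internal alkenes (PdCl2/DMA/O2, or Pd(OAc)2/HBF4/benzoquinone) and the aldehyde-selective anti-Markovnikov Wacker oxidation of styrenes. No stereocentre is formed.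

**Compound list**
1 | 1-bromoicosane | CCCCCCCCCCCCCCCCCCCCBr | starting material
2 | triphenylphosphine | c1ccc(cc1)P(c1ccccc1)c1ccccc1 | starting material
3 | 3,5-dihydroxybenzaldehyde | O=Cc1cc(O)cc(O)c1 | starting material
4 | icosyl(triphenyl)phosphonium bromide (not isolated) | CCCCCCCCCCCCCCCCCCCC[P+](c1ccccc1)(c1ccccc1)c1ccccc1.[Br-] | intermediate
5 | icosylidene(triphenyl)phosphorane, the C20 ylide (not isolated) | CCCCCCCCCCCCCCCCCCCC=P(c1ccccc1)(c1ccccc1)c1ccccc1 | intermediate
6 | 5-(henicos-1-en-1-yl)benzene-1,3-diol, Z/E mixture with Z major, used as the mixture, so the geometry is left open in the SMILES | CCCCCCCCCCCCCCCCCCCC=Cc1cc(O)cc(O)c1 | intermediate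
7 | 5-(2-hydroxyhenicos-1-en-1-yl)benzene-1,3-diol, the C2 enol, geometry open (not isolated) | CCCCCCCCCCCCCCCCCCCC(O)=Cc1cc(O)cc(O)c1 | intermediate
8 | 1-(3,5-dihydroxyphenyl)henicosan-2-one, achiral | CCCCCCCCCCCCCCCCCCCC(=O)Cc1cc(O)cc(O)c1 | target

**Total step count:** 2
**Longest linear sequence:** 2

**Steps most likely to fail.** The route has only two steps, so step 1 is ranked twice, once for each of its two stages.

1. **Step 2 (the proposed new step).** Oxygen may go partly to C1 and give the regioisomeric aryl ketone. The cationic palladium may palladate the electron-rich ring, or fall out as palladium black before O2 re-oxidises it. The fallback uses known chemistry only, sets out from 6 and comes back at 8. Prilezhaev epoxidation of 6 with mCPBA (NaHCO3, CH2Cl2, 0 °C) gives 5-(3-nonadecyloxiran-2-yl)benzene-1,3-diol F1 as a racemic cis/trans mixture. F1 is then isomerised with Pd(OAc)2 (5 mol %) and PBu3 (15 mol %) in refluxing tBuOH. Zerovalent palladium formed in the flask opens the benzylic C–O bond, and β-hydride elimination at C2 followed by release of the enolate gives 8. This is a Meinwald-type epoxide-to-ketone isomerisation under neutral conditions that free phenols tolerate. It costs one extra step.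

2. **Step 1, olefination stage.** The dipotassium salt of 3 is poorly soluble in THF and may react so slowly that the ylide decays. The fallback sets out from 3 and ylide 5 and comes back at 6. TBSCl and imidazole in DMF turn 3 into 3,5-bis[(tert-butyldimethylsilyl)oxy]benzaldehyde F2. F2 is added to 5, now made with only one equivalent of KOtBu per phosphonium salt, and gives 1,3-bis[(tert-butyldimethylsilyl)oxy]-5-(henicos-1-en-1-yl)benzene F3. TBAF in THF at 0 °C frees 6.

3. **Step 1, salt-forming stage.** Incomplete quaternisation in the melt would leave 1, which O-alkylates the phenoxides, and the waxy salt 4 cannot be purified in a one-flask run. The fallback drops phosphorus altogether, sets out from 1 and 3 and comes back at 6. Mg in THF converts 1 into icosylmagnesium bromide F4. Aldehyde 3 is first deprotonated with iPrMgCl (2.1 equiv), then F4 (1.2 equiv) is added, giving racemic 5-(1-hydroxyhenicosyl)benzene-1,3-diol F5. Thermal dehydration of this benzylic alcohol in DMSO at 160 °C, under neutral conditions so that no Friedel–Crafts alkylation of the resorcinol occurs, gives 6, mainly as the E isomer, which step 2 accepts equally.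

**Further compounds**
F1 | step 2 | 5-(3-nonadecyloxiran-2-yl)benzene-1,3-diol (racemic cis/trans mixture) | CCCCCCCCCCCCCCCCCCCC1OC1c2cc(O)cc(O)c2
F2 | step 1 | 3,5-bis[(tert-butyldimethylsilyl)oxy]benzaldehyde | O=Cc1cc(O[Si](C)(C)C(C)(C)C)cc(O[Si](C)(C)C(C)(C)C)c1
F3 | step 1 | 1,3-bis[(tert-butyldimethylsilyl)oxy]-5-(henicos-1-en-1-yl)benzene (Z/E mixture) | CCCCCCCCCCCCCCCCCCCC=Cc1cc(O[Si](C)(C)C(C)(C)C)cc(O[Si](C)(C)C(C)(C)C)c1
F4 | step 1 | icosylmagnesium bromide | CCCCCCCCCCCCCCCCCCCC[Mg]Br
F5 | step 1 | 5-(1-hydroxyhenicosyl)benzene-1,3-diol (racemic) | CCCCCCCCCCCCCCCCCCCCC(O)c1cc(O)cc(O)c1
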